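**Strategy.** The route cuts ring B of the labdane core at C7–C8 and C9–C10 and remakes both bonds in one intermolecular Diels–Alder reaction between the ring-A diene C7=C6–C5=C10 of vinylcyclohexene 12 and methyl but-2-ynoate 13. The step exploits the 1,2-relationship of the C17 methyl on C8 and the C11 branch on C9, both flanking the fully substituted C10 in ring B. One operation closes ring B, creates C10 with its angular methyl and installs both substituents. The precursor is (S)-methyl 1,3-dimethyl-2-vinylcyclohex-2-ene-1-carboxylate, whose C4 quaternary centre (its ester is the later C19) steers the face of attack.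

Key step: step 6

Assumption: the lithium aza-enolate of the D-valine-derived enamine 3 is taken to be methylated, in toluene with one equivalent of HMPA, on the face that leads to the (S) keto ester 6; should the sense be the opposite, L-valine tert-butyl ester gives 6 by the same two steps.

Remark on numbering: labdane positions of the target are used for all ring compounds (ring A = C1–C5, C10; ring B = C5–C10; C11 on C9, C17 on C8, C18 (α) and C19 (β) on C4, C20 on C10).

**Step 1**
Reactants: 1 methyl 2-oxocyclohexane-1-carboxylate; 2 D-valine tert-butyl ester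
Product: 3 methyl 2-{[(2R)-1-tert-butoxy-3-methyl-1-oxobutan-2-yl]amino}cyclohex-1-ene-1-carboxylate
Conditions: BF3·OEt2 (cat.), benzene, reflux, Dean–Stark
Reagents that add atoms: none
Why: Acid-catalysed condensation of the β-keto ester with the primary amine (enamine formation) gives the hydrogen-bonded enamino ester and is driven by azeotropic removal of water.

**Step 2**
Reactants: 3 chiral enamino ester
Product: 6 methyl (S)-1-methyl-2-oxocyclohexane-1-carboxylate, via lithium aza-enolate 4 (not isolated), via ketimine 5 (not isolated)
Conditions: LiN(iPr)2, toluene, −78 °C; HMPA (1 equiv), MeI, −78 → −40 °C; then 1 M aq. HCl, rt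
Reagents that add atoms: iodomethane, CI; water, O
Why: Deprotonation gives a chelated lithium aza-enolate whose valine isopropyl group screens one face, so C-methylation (asymmetric alkylation of a chiral amino-ester enamine) should set the C4 quaternary centre as (S), and acid hydrolysis of the ketimine releases the keto ester and the auxiliary.

**Step 3**
Reactants: 6 methyl (S)-1-methyl-2-oxocyclohexane-1-carboxylate
Product: 8 methyl (1S)-1,3-dimethyl-2-oxocyclohexane-1-carboxylate (epimers at C3), via lithium enolate 7 (not isolated)
Conditions: LiN(iPr)2, THF, −78 °C; MeI, −78 → 0 °C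
Reagents that add atoms: iodomethane, CI
Why: The ketone can enolise only at its methylene, so enolate formation and SN2 methylation (enolate alkylation) place the future C20 methyl, and the new centre need not be controlled because it becomes sp2 in the next step.

**Step 4**
Reactants: 8 methyl (1S)-1,3-dimethyl-2-oxocyclohexane-1-carboxylate
Product: 10 methyl (S)-1,3-dimethyl-2-{[(trifluoromethyl)sulfonyl]oxy}cyclohex-2-ene-1-carboxylate, via potassium enolate 9 (not isolated)
Conditions: KN(SiMe3)2, THF, −78 → −20 °C; PhNTf2, −78 °C → rt
Reagents that add atoms: N-phenylbis(trifluoromethanesulfonimide), O=S(=O)(N(c1ccccc1)S(=O)(=O)C(F)(F)F)C(F)(F)F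
Why: Enolisation is possible only toward the methyl-bearing carbon, so the single tetrasubstituted potassium enolate is trapped on oxygen by the triflimide (enol triflate formation).

**Step 5**
Reactants: 10 enol triflate; 11 tributyl(vinyl)stannane
Product: 12 methyl (S)-1,3-dimethyl-2-vinylcyclohex-2-ene-1-carboxylate
Conditions: Pd(PPh3)4 (5 mol %), LiCl (3 equiv), THF, reflux
Reagents that add atoms: none
Why: Oxidative addition of zerovalent palladium into the vinyl C–O bond, chloride-assisted transfer of the vinyl group from tin and reductive elimination give the 1,3-diene (Stille coupling of an enol triflate).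

**Step 6**
Reactants: 12 methyl (S)-1,3-dimethyl-2-vinylcyclohex-2-ene-1-carboxylate; 13 methyl but-2-ynoate
Product: 14 dimethyl 12,13,14,15,16-pentanorlabda-5,8-diene-11,19-dioate [dimethyl (5S,8aS)-2,5,8a-trimethyl-3,5,6,7,8,8a-hexahydronaphthalene-1,5-dicarboxylate; 10β-methyl cis to the 4β-ester]
Conditions: 13 (5 equiv), BHT (cat.), CH2Cl2, 1.3 GPa (13 kbar), 45 °C, 3 d
Reagents that add atoms: none
Why: The reaction is a concerted, asynchronous, suprafacial [4+2] cycloaddition of normal electron demand between the s-cis diene C7=C6–C5=C10 and the triple bond of 13; the closest known type is the Diels–Alder reaction of 2-methyl-1-vinylcyclohexenes with acetylenic esters, which gives angular-methyl hexahydronaphthalenes and is accelerated by pressure when the diene is hindered. Ring B is closed by intermolecular cycloaddition, the bonds C7–C8 and C9–C10 forming in the same step to give a cyclohexa-1,4-diene. The one new stereocentre, C10, is controlled by the C4 quaternary centre: in the half-chair of ring A the slimmer CO2Me takes the pseudoaxial site and the C4 methyl the pseudoequatorial one, the ynoate bonds to C10 on the face away from the pseudoaxial ester, and the C20 methyl bends toward that ester, so C20 and C19 end cis. Regioselectivity is needed and should follow from the orbital coefficients, since the unsubstituted terminus C7 (C10 being the dialkylated donor end) joins the β-carbon of the ynoate, which places the ester carbon C11 on C9 beside C10 and the methyl on C8. An alkyne partner adds no further stereocentre and leaves C7 doubly allylic and γ to the ester, which step 7 uses.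

**Step 7**
Reactants: 14 5,8-diene diester
Product: 16 dimethyl 12,13,14,15,16-pentanorlabda-5,7-diene-11,19-dioate (9α-H, 9β-ester), via potassium trienolate 15 (not isolated)
Conditions: KN(SiMe3)2 (1.3 equiv), THF, −78 → −30 °C; then AcOH, THF, −78 °C
Reagents that add atoms: none
Why: The doubly allylic C7–H, γ to the C11 ester, is the most acidic position while C5=C6 is still present (after its saturation the C17 methyl cis to the ester would compete), and kinetic protonation of the trienolate at its α-carbon C9 from the α face, anti to C20, should give the deconjugated ester with 9α-H and C7=C8 in place (deconjugative isomerisation of an unsaturated ester through its extended enolate), any 14 re-formed by protonation at C7 being recycled.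

**Step 8**
Reactants: 16 5,7-diene diester
Product: 17 dimethyl 12,13,14,15,16-pentanorlabd-7-ene-11,19-dioate (5α-H, 9α-H; trans ring fusion)
Conditions: H2 (1 atm, stopped after 1 equiv), PtO2 (cat.), EtOAc, rt
Reagents that add atoms: none
Why: The homoannular diene should bind to the catalyst on its α face (the β face is screened by C20 and the axial C19 ester) and take up hydrogen across C5=C6 to give 5α-H, because delivery to C8 would push the C17 methyl into a 1,3-diaxial clash with C20, the same bias by which ring-B 5,7-dienes of steroids give 7-enes (partial hydrogenation of a conjugated diene).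

**Step 9**
Reactants: 17 7-ene diester
Product: 18 methyl 11-hydroxy-12,13,14,15,16-pentanorlabd-7-en-19-oate
Conditions: iBu2AlH (2.5 equiv), CH2Cl2, −78 → −30 °C; aq. potassium sodium tartrate
Reagents that add atoms: none
Why: The bulky aluminium hydride should reduce the equatorial C11 ester on a methine carbon and leave the axial C19 ester on quaternary C4, which is screened by the 1,3-diaxial C20 methyl (chemoselective ester reduction on steric grounds, as known for axial C4 esters of resin-acid skeletons).

**Step 10**
Reactants: 18 hydroxy ester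
Product: 19 methyl 11-oxo-12,13,14,15,16-pentanorlabd-7-en-19-oate
Conditions: Dess–Martin periodinane, pyridine, CH2Cl2, 0 °C → rt
Reagents that add atoms: none
Why: Dess–Martin oxidation of the primary alcohol under pyridine buffering is mild and non-basic, so the C9 stereocentre and the β,γ-double bond of the aldehyde should stay untouched.

**Step 11**
Reactants: 19 aldehyde ester
Product: 20 methyl 13,14,15,16-tetranorlabda-7,11-dien-19-oate (C9 vinyl compound)
Conditions: Ph3PCH3Br, KN(SiMe3)2, THF, 0 °C; then 19, −78 → 0 °C
Reagents that add atoms: methyltriphenylphosphonium bromide, [Br-].C[P+](c1ccccc1)(c1ccccc1)c1ccccc1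
Why: Wittig methylenation with the unstabilised ylide at low temperature should outrun enolisation of the hindered C9–H and turns the aldehyde into the C11=C12 vinyl group without touching the C19 ester.

**Step 12**
Reactants: 20 vinyl ester
Product: 21 13,14,15,16-tetranorlabda-7,11-dien-19-ol
Conditions: LiAlH4, THF, reflux; then H2O, 0 °C
Reagents that add atoms: none
Why: With no other reducible group left, the complex hydride at reflux reduces the hindered C19 ester to the neopentyl primary alcohol (ester reduction).

**Step 13**
Reactants: 21 C19 alcohol; 22 tigloyl chloride [(E)-2-methylbut-2-enoyl chloride]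
Product: 23 13,14,15,16-tetranorlabda-7,11-dien-19-yl (E)-2-methylbut-2-enoate
Conditions: DMAP, pyridine, CH2Cl2, rt → 40 °C
Reagents that add atoms: none
Why: DMAP-catalysed acyl transfer from the acid chloride esterifies the neopentyl alcohol, and the E geometry of the tiglate, being the stable one, is retained.

**Step 14**
Reactants: 24 but-2-ynoic acid; 25 2-(trimethylsilyl)ethanol
Product: 26 2-(trimethylsilyl)ethyl but-2-ynoate
Conditions: DCC, DMAP (cat.), CH2Cl2, 0 °C → rt
Reagents that add atoms: none
Why: Carbodiimide activation with DMAP acyl transfer (Steglich esterification) gives the silylethyl ester, chosen so that the C15 acid can later be freed without touching the tiglate.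

**Step 15**
Reactants: 26 2-(trimethylsilyl)ethyl but-2-ynoate
Product: 27 2-(trimethylsilyl)ethyl (Z)-3-iodobut-2-enoate
Conditions: NaI, AcOH, 80 °C
Reagents that add atoms: sodium iodide, [Na+].[I-]
Why: Iodide adds to the β-carbon of the acid-activated ynoate and protonation follows anti (hydroiodination of an alk-2-ynoate), which gives the Z iodo-enoate with iodine and ester cis.

**Step 16**
Reactants: 23 vinyl tiglate; 27 2-(trimethylsilyl)ethyl (Z)-3-iodobut-2-enoate
Product: 29 2-(trimethylsilyl)ethyl (13Z)-19-[(E)-2-methylbut-2-enoyloxy]labda-7,13-dien-15-oate, via alkylborane 28 (not isolated)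
Conditions: 9-BBN, THF, 0 °C → rt; then 27, PdCl2(dppf) (5 mol %), AsPh3, Cs2CO3, DMF/H2O, rt
Reagents that add atoms: none
Why: 9-BBN adds anti-Markovnikov to the only monosubstituted alkene (the trisubstituted ring alkene and the electron-poor tiglate are inert at room temperature), and the B-alkyl Suzuki–Miyaura coupling at zerovalent palladium formed in the flask joins C12 to C13 with retention of the iodoalkene geometry, so C12 and the ester stay cis (13Z).

**Step 17**
Reactants: 29 silylethyl ester
Product: 30 (13Z)-19-[(E)-2-methylbut-2-enoyloxy]labda-7,13-dien-15-oic acid (4S,5R,9S,10R), the target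
Conditions: Bu4NF, THF, 0 °C → rt; then dil. aq. HCl (pH 3)
Reagents that add atoms: none
Why: Fluoride attacks silicon and the 2-(trimethylsilyl)ethyl ester fragments to ethene, fluorosilane and the carboxylate (fluoride-induced β-elimination), conditions that should leave the hindered tiglate and both alkenes alone.

**Compound list**
1 | methyl 2-oxocyclohexane-1-carboxylate | COC(=O)C1CCCCC1=O | starting material
2 | D-valine tert-butyl ester | CC(C)[C@@H](N)C(=O)OC(C)(C)C | starting material
3 | methyl 2-{[(2R)-1-tert-butoxy-3-methyl-1-oxobutan-2-yl]amino}cyclohex-1-ene-1-carboxylate | COC(=O)C1=C(N[C@H](C(C)C)C(=O)OC(C)(C)C)CCCC1 | intermediate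
4 | lithium aza-enolate of 3 | COC(=O)C1=C([N-][C@H](C(C)C)C(=O)OC(C)(C)C)CCCC1.[Li+] | intermediate (not isolated)
5 | methyl (1S)-2-{[(2R)-1-tert-butoxy-3-methyl-1-oxobutan-2-yl]imino}-1-methylcyclohexane-1-carboxylate | COC(=O)[C@@]1(C)CCCCC1=N[C@H](C(C)C)C(=O)OC(C)(C)C | intermediate (not isolated)
6 | methyl (S)-1-methyl-2-oxocyclohexane-1-carboxylate | COC(=O)[C@@]1(C)CCCCC1=O | intermediate
7 | lithium enolate of 6 | COC(=O)[C@@]1(C)CCCC=C1[O-].[Li+] | intermediate (not isolated)
8 | methyl (1S)-1,3-dimethyl-2-oxocyclohexane-1-carboxylate (C3 epimers) | COC(=O)[C@@]1(C)CCCC(C)C1=O | intermediate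
9 | potassium enolate of 8 | COC(=O)[C@@]1(C)CCCC(C)=C1[O-].[K+] | intermediate (not isolated)
10 | methyl (S)-1,3-dimethyl-2-{[(trifluoromethyl)sulfonyl]oxy}cyclohex-2-ene-1-carboxylate | COC(=O)[C@@]1(C)CCCC(C)=C1OS(=O)(=O)C(F)(F)F | intermediate
11 | tributyl(vinyl)stannane | C=C[Sn](CCCC)(CCCC)CCCC | starting material
12 | methyl (S)-1,3-dimethyl-2-vinylcyclohex-2-ene-1-carboxylate | COC(=O)[C@@]1(C)CCCC(C)=C1C=C | intermediate
13 | methyl but-2-ynoate | CC#CC(=O)OC | starting material
14 | dimethyl 12,13,14,15,16-pentanorlabda-5,8-diene-11,19-dioate | COC(=O)[C@@]1(C)CCC[C@]2(C)C(C(=O)OC)=C(C)CC=C12 | intermediate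
15 | potassium trienolate of 14 (O–C11=C9, C8=C7, C6=C5) | COC(=O)[C@@]1(C)CCC[C@]2(C)C(=C(OC)[O-])C(C)=CC=C12.[K+] | intermediate (not isolated)
16 | dimethyl 12,13,14,15,16-pentanorlabda-5,7-diene-11,19-dioate (9α-H) | COC(=O)[C@@]1(C)CCC[C@]2(C)[C@@H](C(=O)OC)C(C)=CC=C12 | intermediate
17 | dimethyl 12,13,14,15,16-pentanorlabd-7-ene-11,19-dioate (5α-H, 9α-H) | COC(=O)[C@@]1(C)CCC[C@]2(C)[C@@H](C(=O)OC)C(C)=CC[C@@H]12 | intermediate
18 | methyl 11-hydroxy-12,13,14,15,16-pentanorlabd-7-en-19-oate | COC(=O)[C@@]1(C)CCC[C@]2(C)[C@@H](CO)C(C)=CC[C@@H]12 | intermediate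
19 | methyl 11-oxo-12,13,14,15,16-pentanorlabd-7-en-19-oate | COC(=O)[C@@]1(C)CCC[C@]2(C)[C@@H](C=O)C(C)=CC[C@@H]12 | intermediate
20 | methyl 13,14,15,16-tetranorlabda-7,11-dien-19-oate | COC(=O)[C@@]1(C)CCC[C@]2(C)[C@@H](C=C)C(C)=CC[C@@H]12 | intermediate
21 | 13,14,15,16-tetranorlabda-7,11-dien-19-ol | OC[C@@]1(C)CCC[C@]2(C)[C@@H](C=C)C(C)=CC[C@@H]12 | intermediate
22 | tigloyl chloride [(E)-2-methylbut-2-enoyl chloride] | C/C=C(\C)C(=O)Cl | starting material
23 | 13,14,15,16-tetranorlabda-7,11-dien-19-yl (E)-2-methylbut-2-enoate | C/C=C(\C)C(=O)OC[C@@]1(C)CCC[C@]2(C)[C@@H](C=C)C(C)=CC[C@@H]12 | intermediate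
24 | but-2-ynoic acid | CC#CC(=O)O | starting material
25 | 2-(trimethylsilyl)ethanol | C[Si](C)(C)CCO | starting material
26 | 2-(trimethylsilyl)ethyl but-2-ynoate | CC#CC(=O)OCC[Si](C)(C)C | intermediate
27 | 2-(trimethylsilyl)ethyl (Z)-3-iodobut-2-enoate | C/C(I)=C/C(=O)OCC[Si](C)(C)C | intermediate
28 | 9-[19-tigloyloxy-13,14,15,16-tetranorlabd-7-en-12-yl]-9-borabicyclo[3.3.1]nonane | C/C=C(\C)C(=O)OC[C@@]1(C)CCC[C@]2(C)[C@@H](CCB3C4CCCC3CCC4)C(C)=CC[C@@H]12 | intermediate (not isolated)
29 | 2-(trimethylsilyl)ethyl (13Z)-19-[(E)-2-methylbut-2-enoyloxy]labda-7,13-dien-15-oate | C/C=C(\C)C(=O)OC[C@@]1(C)CCC[C@]2(C)[C@@H](CC/C(C)=C\C(=O)OCC[Si](C)(C)C)C(C)=CC[C@@H]12 | intermediate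
30 | (13Z)-19-[(E)-2-methylbut-2-enoyloxy]labda-7,13-dien-15-oic acid | C/C=C(\C)C(=O)OC[C@@]1(C)CCC[C@]2(C)[C@@H](CC/C(C)=C\C(=O)O)C(C)=CC[C@@H]12 | target

**Step count.** Total: 17 steps. Longest linear sequence: 15 steps (steps 1–13, 16, 17); steps 14–15 make the side-chain partner 27.

**Steps most likely to fail**

Step 6. The cycloaddition may be too slow for this hindered diene, so that the diene is lost to polymerisation, or the ynoate may add with the opposite orientation or to the wrong face of C10. The fallback sets out from diene 12 and replaces the ynoate by its allenic isomer, commercial methyl buta-2,3-dienoate (C=C=CC(=O)OC), whose electron-poor 2,3-double bond is a far better 2π partner (EtAlCl2, CH2Cl2, −78 → 0 °C, or toluene, 90 °C). The same bonds C7–C8 and C9–C10 form, the central allene carbon joining C7, and the product is dimethyl 12,13,14,15,16-pentanorlabda-5,8(17)-diene-11,19-dioate F1, whose C9 configuration is irrelevant. DBU in CH2Cl2 at rt then moves the exocyclic double bond into conjugation with the C11 ester, and the route is rejoined at 14.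

Step 8. Hydrogen may be delivered to C7=C8 or 1,4 across the diene instead of to C5=C6, or the alkene left behind may migrate into conjugation with the ester. The fallback sets out from 14 and hydrogenates first (H2, Pd/C, EtOAc), when C5=C6 is the only alkene open to the catalyst, to give dimethyl 12,13,14,15,16-pentanorlabd-8-ene-11,19-dioate F2. Radical bromination (NBS, AIBN cat., PhCF3, reflux) at the ring allylic methylene gives dimethyl 7-bromo-12,13,14,15,16-pentanorlabd-8-ene-11,19-dioate F3. Zinc dust in AcOH/Et2O at 0 °C then reduces the carbon–bromine bond to a zinc dienolate, which is protonated at C9 from the α face, and the route is rejoined at 17. This path also bypasses step 7.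

Step 9. Discrimination between the two esters may be incomplete, with partial reduction at C19 or stalling at the aldehyde stage at C11. The fallback sets out from 17 and reduces both esters (LiAlH4, THF, reflux) to 12,13,14,15,16-pentanorlabd-7-ene-11,19-diol F4. Oxoammonium oxidation (TEMPO cat., PhI(OAc)2, CH2Cl2, rt) should take the β-branched C11 hydroxyl and leave the axial neopentyl C19 hydroxyl, giving 19-hydroxy-12,13,14,15,16-pentanorlabd-7-en-11-al F5. Methylenation with excess ylide (Ph3PCH3Br, KN(SiMe3)2, THF, −78 → 0 °C) rejoins the route at 21.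

**Further compounds**
F1 | step 6 | dimethyl 12,13,14,15,16-pentanorlabda-5,8(17)-diene-11,19-dioate (C9 epimers) | COC(=O)[C@@]1(C)CCC[C@]2(C)C(C(=O)OC)C(=C)CC=C12
F2 | step 8 | dimethyl 12,13,14,15,16-pentanorlabd-8-ene-11,19-dioate (5α-H) | COC(=O)[C@@]1(C)CCC[C@]2(C)C(C(=O)OC)=C(C)CC[C@@H]12
F3 | step 8 | dimethyl 7-bromo-12,13,14,15,16-pentanorlabd-8-ene-11,19-dioate (C7 epimers) | COC(=O)[C@@]1(C)CCC[C@]2(C)C(C(=O)OC)=C(C)C(Br)C[C@@H]12
F4 | step 9 | 12,13,14,15,16-pentanorlabd-7-ene-11,19-diol | OC[C@@]1(C)CCC[C@]2(C)[C@@H](CO)C(C)=CC[C@@H]12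
F5 | step 9 | 19-hydroxy-12,13,14,15,16-pentanorlabd-7-en-11-al | OC[C@@]1(C)CCC[C@]2(C)[C@@H](C=O)C(C)=CC[C@@H]12
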